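## Structural features

Kanzonol X is an isoflavan: a chroman (benzo ring A fused to the dihydropyran ring C, O1–C2–C3–C4) that carries a 2',4'-dihydroxyphenyl ring B at C3. The only stereocentre is C3 (R). It has no stereogenic neighbour and sits between two methylene groups (C2 and C4), so it must be set by a reagent-controlled step. Each aromatic ring bears a 3-methylbut-2-enyl (prenyl) group on the carbon lying between two oxygens: C8 between O1 and the C7 hydroxyl, C3' between the C2' and C4' hydroxyls. On a free resorcinol these are the hardest positions to alkylate, because O-alkylation and attack at the less hindered ring carbons compete. The fragile groups are the three electron-rich phenols and the two prenyl double bonds: under acid a prenyl group adds the neighbouring phenol oxygen to give a 2,2-dimethylchroman, and it survives neither hydrogenolysis nor ozonolysis, which narrows the choice of protecting groups. The real difficulty is therefore regiochemical (two prenyl groups between oxygens), combined with one isolated stereocentre. The key step exploits ring B read as a cyclohexane-1,3-dione: C2' and C4' are the carbonyl carbons, C3' is the doubly activated carbon, C1' is the α-carbon of a methyl ketone (C1'–C2'(=O)–C3'H3) attached to C3, and C4'–C5'–C6' is an acrylate.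

## Logic of the disconnections

22 ⇒ 21. The O7–CH2 acetal bond is cut. O7 has to be masked while alkoxide, hydroxide and silyl triflate act on ring B. Nothing is gained in skeleton; the forward step must cleave one aryl acetal under acid mild enough to leave two prenyl/phenol pairs alone.

21 ⇒ 18. Ring B is taken out of the aromatic state: C5'–C6' becomes saturated and C2'/C4' become carbonyls. In the dione, C3' is a carbon acid, so the prenyl group can be placed by enolate C-alkylation instead of electrophilic substitution between two phenols. The forward step must dehydrogenate in the presence of two trisubstituted alkenes.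

18 ⇒ 17 + 3. The C3'–CH2 bond of the ring B prenyl group is cut. The dione has only one doubly activated carbon, so the position is unambiguous; the forward step must favour C- over O-alkylation.

17 ⇒ 14 + 15. C1'–C6' and C3'–C4' are cut, which dissolves ring B into a methyl ketone hanging on C3 and a three-carbon acrylate. A whole ring is removed in one operation. The forward step must make the Michael bond at the internal α-carbon and the Claisen bond from the methyl carbon, and it must not touch C3.

14 ⇒ 13 ⇒ 12. The O7 acetal and then O1–C2 are cut, opening ring C to a phenol and a primary alcohol. The reacting carbon is C2, so C3 is not involved. Only O8a can reach C2, so the ring closure itself distinguishes the two phenols of 12, and O7 can be protected afterwards without any selectivity question. The forward closure must be faster than intermolecular etherification.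

12 ⇒ 11. The C2'–C3' bond (carbonyl to methyl) is cut. The hydroxy ketone is stored as a γ-lactone in which C2 and C2' are already differentiated. The forward step needs a single addition of a methyl nucleophile to the lactone.

11 ⇒ 8. The lactone C–O bond is cut, C2 returns to the ester level, and the two ring A acetals are restored. This leads to a succinic half-ester whose acid and ester differ in reactivity. The forward step must reduce the ester beside the carboxylate; the acid used for lactonisation also removes both acetals, which is acceptable because the strongly basic chemistry on ring A is finished at that point.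

8 ⇒ 7. The C3–H and C4–H bonds are removed, tracing the stereocentre to the two faces of a trisubstituted alkene that carries a chelating carboxylate. The forward hydrogenation must select one face and leave the prenyl alkene alone.

7 ⇒ 5 + 6. The C3=C4 double bond is cut (Stobbe condensation). Compound 6 supplies C2, C3, C1' and C2' in one piece, and 5 is the ring A aldehyde. The forward step must give the half-ester with the ester on the alkene carbon.

5 ⇒ 4 ⇒ 2 + 3 ⇒ 1. The C4–C4a bond (formyl group) and the C8–CH2 bond (prenyl) are cut, then the two acetals. Both carbon substituents are placed by directed metalation, which is the reason for the acetal groups. The order matters: prenyl first at the carbon between the two acetals, then formyl ortho to one of them.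

## Other disconnections considered

Alternative 1: The cut runs through C3–C1' and C4–C4a, so that C3 and C4 come from vinylboronic acid pinacol ester A4 and both aryl rings arrive intact; C2 is added afterwards. In the forward sense, the aryllithium made from ring B bromide A2 by halogen–lithium exchange adds to A4. The resulting boron ate complex is coupled with ring A bromide A3 under Pd(OAc)2, a MandyPhos ligand and NaOTf: the arylpalladium electrophile activates the vinyl group, the ring B aryl shifts from boron to C3, and A1 forms with C3 set by the ligand. One-carbon homologation of the C–B bond with retention, oxidation to the primary alcohol, desilylation, Mitsunobu closure and removal of three acetals would complete the synthesis.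
- In its favour: it is convergent; both bromides can be derived from intermediate 4 of the present route; the stereocentre is created in the fragment-joining step; ring B never leaves the aromatic state, so no late dehydrogenation is needed. In step count (about ten to eleven operations, longest line about eight) it is the better plan. In regiocontrol of the two prenyl groups it is the equal, since it uses the same metalation between two acetal oxygens.
- Against it here: boron ends on C3, the carbon that must carry C2, so the key product is one carbon short and needs a chloromethyllithium homologation at a hindered secondary benzylic boronate. Both coupling partners carry an ortho oxygen substituent, A3 a bulky silyl ether next to the reacting carbon, which puts the enantioselective 1,2-metallate shift at the edge of the usual scope. Benzylic boronates of this kind are prone to protodeboronation. The end game removes three acetals with acid next to two prenyl groups, against one in the chosen plan.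
- Comparison: both plans set the stereocentre catalytically. The chosen plan does so in a hydrogenation of a chelating substrate class with broad, predictable scope, and pays for that with linearity.

Alternative 2: Here ring A is the ring that is built. C8–C8a, C6–C7 and C4a–C8a are cut, leading back to the prenylated siloxyalkyne A7 and the diazo enone A6, which already holds C2, C3 and ring B. Irradiation of A6 triggers a Wolff rearrangement to a vinylketene. [2+2] cycloaddition with A7, four-electron opening of the cyclobutenone and six-electron closure of the dienylketene give phenol A5, with the C8a hydroxyl free, O7 silylated and the prenyl group at C8.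
- In its favour: the substitution pattern of ring A, including the prenyl group between two oxygens, follows from the mechanism without directing-group chemistry. The two ring A oxygens emerge differentiated (free phenol for ring C closure, fluoride-labile silyl ether at O7). On this point it is the better plan, because the present route strips both acetals and reinstalls one; it also avoids acid for the ring A deprotection.
- Against it here: the most elaborate step is spent on the simpler, achiral ring, while the C3 stereocentre and the prenylated ring B must be solved beforehand in A6 by separate asymmetric chemistry. A6 (diazo transfer onto an enone) and A7 (an ynol silyl ether) are sensitive and each needs several steps. The ketene and carbene intermediates are generated in the presence of three trisubstituted alkenes that can intercept them by cycloaddition or cyclopropanation.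
- Comparison: in step economy it is clearly the longer plan (two multi-step fragments, then desilylation, Mitsunobu closure and deprotection). Mechanistically it is a pericyclic cascade under neutral conditions against ionic enolate chemistry; it is the equal of the chosen plan in that neither disturbs C3 once set.

Alternative 3: The cut goes through C3–C4 and O1–C2. Mild base eliminates sulfinate from the ring A benzylic sulfone A9 to release the ortho-quinone methide. The enamine formed from the ring B arylacetaldehyde A10 and a diarylprolinol trimethylsilyl ether adds to the methide carbon, and the phenoxide closes on C2 to give lactol A8. Reduction of the lactol to the diol, Mitsunobu closure (or direct reductive removal of the anomeric hydroxyl) and deprotection follow.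
- In its favour: two bonds of ring C and the stereocentre are formed in one organocatalytic step; the two fragments both derive from aldehyde chemistry close to 5; the sequence is short (about ten steps). In step economy and convergence it is the better plan.
- Against it here: in A8, C3 is benzylic and α to a masked aldehyde, so the open hydroxy aldehyde can enolise and the enantiomeric purity is at risk until C2 is reduced. The electron-rich, ortho-disubstituted quinone methide is a weak electrophile that can dimerise, and the arylacetaldehyde is prone to self-aldol condensation. C2 arrives at the wrong oxidation level and costs extra steps. Three acetals must again be cleaved next to prenyl groups.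
- Comparison: in regiocontrol of the prenyl groups it is the equal of the chosen plan (same metalation chemistry). In stereochemical security it is weaker, since in the chosen plan C3 is never α to a carbonyl after it is set.

Key step: step 10

Remarks on the chemistry:
- Atom labels: chroman O1, C2–C4, C4a, C5–C8, C8a; ring B C1'–C6'. The same labels are used for these carbons in the non-aromatic intermediates.
- Diones 17 and 18 are drawn as diketo tautomers and carried as mixtures of epimers at C1' (and C3'), since both centres become sp2 on aromatisation.
- The (S,S) antipode of the bisphospholane ligand is assumed to deliver the (R) acid 8, by analogy with related itaconate half-esters; the enantiomeric ligand is equally available if the sense proves opposite.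

## Route

Step 1
Reactants: 1 resorcinol
Product: 2 1,3-bis(methoxymethoxy)benzene
Conditions: NaH (2.4 equiv), MOMCl (2.4 equiv), DMF, 0 °C → rt
Reagents that add atoms: chloromethyl methyl ether (MOMCl), COCCl
Why: Williamson-type O-alkylation of both phenoxides; the acetals are base-stable and act as directing groups for the two ortho-metalations that follow.

Step 2
Reactants: 2 1,3-bis(methoxymethoxy)benzene; 3 prenyl bromide (1-bromo-3-methylbut-2-ene)
Product: 4 1,3-bis(methoxymethoxy)-2-(3-methylbut-2-enyl)benzene
Conditions: n-BuLi (1.15 equiv), THF, 0 °C → rt; CuI (10 mol %), 3 (1.3 equiv), −40 °C → rt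
Reagents that add atoms: none
Why: Directed ortho-metalation; the carbon between the two acetal oxygens is lithiated through cooperative coordination, and copper-assisted SN2 alkylation with the primary allylic bromide gives the linear prenyl arene (future C8).

Step 3
Reactants: 4 1,3-bis(methoxymethoxy)-2-(3-methylbut-2-enyl)benzene
Product: 5 2,4-bis(methoxymethoxy)-3-(3-methylbut-2-enyl)benzaldehyde
Conditions: n-BuLi (1.3 equiv), TMEDA (1.3 equiv), THF, −20 → 0 °C; DMF (3 equiv), 0 °C → rt; H2O
Reagents that add atoms: N,N-dimethylformamide, CN(C)C=O
Why: Second directed ortho-metalation at one of the two equivalent positions ortho to an acetal, then formylation of the aryllithium with DMF; the new carbon is the future C4.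

Step 4
Reactants: 5 2,4-bis(methoxymethoxy)-3-(3-methylbut-2-enyl)benzaldehyde; 6 dimethyl succinate
Product: 7 (E)-4-[2,4-bis(methoxymethoxy)-3-(3-methylbut-2-enyl)phenyl]-3-(methoxycarbonyl)but-3-enoic acid
Conditions: KOtBu (1.5 equiv), 6 (1.5 equiv), t-BuOH, 50 °C; 1 M HCl, 0 °C (pH 3)
Reagents that add atoms: none
Why: Stobbe condensation: aldol addition of the succinate enolate, lactonisation to the paraconic ester and E1cB ring opening give the (E)-alkylidene half-ester, with the ester on the alkene carbon and the free acid on the CH2, the differentiation that step 6 needs.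

Step 5
Reactants: 7 (E)-4-[2,4-bis(methoxymethoxy)-3-(3-methylbut-2-enyl)phenyl]-3-(methoxycarbonyl)but-3-enoic acid
Product: 8 (3R)-4-[2,4-bis(methoxymethoxy)-3-(3-methylbut-2-enyl)phenyl]-3-(methoxycarbonyl)butanoic acid
Conditions: [Rh(cod)2]BF4 (1 mol %), (S,S)-Et-DuPhos (1.1 mol %), NaOMe (10 mol %), H2 (5 bar), MeOH, rt
Reagents that add atoms: none
Why: Rhodium-catalysed asymmetric hydrogenation of an itaconate-type half-ester: carboxylate and alkene chelate the cationic rhodium centre and the C2-symmetric bisphospholane selects the alkene face, which sets C3 as (R); the prenyl alkene has no coordinating group and should not be reduced.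

Step 6
Reactants: 8 (3R)-4-[2,4-bis(methoxymethoxy)-3-(3-methylbut-2-enyl)phenyl]-3-(methoxycarbonyl)butanoic acid
Product: 11 (4R)-4-[2,4-dihydroxy-3-(3-methylbut-2-enyl)benzyl]dihydrofuran-2(3H)-one, via hydroxy acid 9 (not isolated), via bis-acetal lactone 10 (not isolated)
Conditions: KOH (1.0 equiv), EtOH, 0 °C; CaCl2, NaBH4, EtOH, −10 °C → rt; 2 M HCl; then HCl (1 M), MeOH, rt → 40 °C
Reagents that add atoms: none
Why: Ca(BH4)2 formed in the flask reduces the ester while the potassium carboxylate is inert; acid then lactonises the γ-hydroxy acid and cleaves both aryl acetals by exchange with methanol, and C3 (β to the lactone carbonyl) cannot epimerise.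

Step 7
Reactants: 11 (4R)-4-[2,4-dihydroxy-3-(3-methylbut-2-enyl)benzyl]dihydrofuran-2(3H)-one
Product: 12 (4R)-4-[2,4-dihydroxy-3-(3-methylbut-2-enyl)benzyl]-5-hydroxypentan-2-one
Conditions: MeLi (3.2 equiv), THF, −78 °C; AcOH, −78 °C → rt
Reagents that add atoms: methyllithium, [Li]C
Why: After deprotonation of the two phenols, methyllithium adds once to the lactone carbonyl; the tetrahedral lithium lactolate is stable at −78 °C, so the ketone appears only on protonation and a second addition is suppressed.

Step 8
Reactants: 12 (4R)-4-[2,4-dihydroxy-3-(3-methylbut-2-enyl)benzyl]-5-hydroxypentan-2-one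
Product: 13 1-[(3R)-7-hydroxy-8-(3-methylbut-2-enyl)chroman-3-yl]propan-2-one
Conditions: PPh3 (1.3 equiv), DIAD (1.3 equiv), THF (0.02 M), 0 °C → rt
Reagents that add atoms: none
Why: Intramolecular Mitsunobu etherification: the primary alcohol is activated as its alkoxyphosphonium ion and displaced by the ortho phenoxide O8a in a 6-exo-tet closure of ring C; the C7 hydroxyl cannot reach C2, and C3 is not a reacting centre, so its configuration is kept.

Step 9
Reactants: 13 1-[(3R)-7-hydroxy-8-(3-methylbut-2-enyl)chroman-3-yl]propan-2-one
Product: 14 1-[(3R)-7-(methoxymethoxy)-8-(3-methylbut-2-enyl)chroman-3-yl]propan-2-one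
Conditions: MOMCl (1.5 equiv), i-Pr2NEt (2.0 equiv), CH2Cl2, 0 °C → rt
Reagents that add atoms: chloromethyl methyl ether (MOMCl), COCCl
Why: O-alkylation of the only remaining phenol under amine base, which leaves the ketone alone; the acetal withstands the alkoxide, hydroxide and silyl triflate conditions that follow.

Step 10
Reactants: 14 1-[(3R)-7-(methoxymethoxy)-8-(3-methylbut-2-enyl)chroman-3-yl]propan-2-one; 15 methyl acrylate
Product: 17 4-[(3R)-7-(methoxymethoxy)-8-(3-methylbut-2-enyl)chroman-3-yl]cyclohexane-1,3-dione (both epimers at C1'), via Michael adduct keto ester 16 (not isolated)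
Conditions: KOtBu (2.2 equiv), THF, −10 °C, 30 min; 15 (1.1 equiv, slow addition), −10 °C → rt; 1 M HCl, 0 °C (pH 4)
Reagents that add atoms: none
Why: Consecutive Michael–Claisen annulation, the known route from substituted acetones and acrylates to 4-substituted cyclohexane-1,3-diones. Under equilibrating conditions (KOtBu with the tert-butanol it forms) the enolates of 14 interconvert, and the more substituted enolate adds through C1' to the β-carbon of 15 (C1'–C6'), as alkoxide-mediated Michael additions of alkyl methyl ketones generally do. Proton transfer then gives the methyl enolate of keto ester 16, whose carbon C3' attacks the ester carbonyl C4' with loss of methoxide (C3'–C4'), a 6-(enolendo)-exo-trig Claisen closure of ring B. Deprotonation of the product between its two carbonyls (pKa about 5) makes the sequence irreversible and shields the dione from further reaction. Once the Michael bond is at C1', only C3' can close a six-membered ring, so the Claisen regiochemistry is fixed by ring size; the Michael regiochemistry is the one selectivity that is not enforced, because addition at the methyl carbon followed by closure from C1' would also give a six-membered ring (the 2-substituted dione), and it is favoured here only by the enolate equilibrium, pre-formation of the enolate and slow addition of 15 at low temperature. C1' becomes a stereocentre without control, which is immaterial because it is enolisable and is flattened on aromatisation. C3 lies β to the ketone, bears no acidic hydrogen and no leaving group, and the aryl ether oxygen sits one carbon further out, so neither epimerisation nor elimination is possible; the acetal and the prenyl group are inert to alkoxide.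

Step 11
Reactants: 17 4-[(3R)-7-(methoxymethoxy)-8-(3-methylbut-2-enyl)chroman-3-yl]cyclohexane-1,3-dione; 3 prenyl bromide (1-bromo-3-methylbut-2-ene)
Product: 18 4-[(3R)-7-(methoxymethoxy)-8-(3-methylbut-2-enyl)chroman-3-yl]-2-(3-methylbut-2-enyl)cyclohexane-1,3-dione (mixture of epimers and enol forms)
Conditions: KOH (1.1 equiv, 1 M aq.), 3 (1.3 equiv), H2O–1,4-dioxane, 0 °C → rt
Reagents that add atoms: none
Why: C-alkylation of the vinylogous carboxylate at C3', its only doubly activated carbon; water solvates the enolate oxygens and steers the allylic bromide to carbon, the established way to 2-allyl- and 2-prenylcyclohexane-1,3-diones.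

Step 12
Reactants: 18 4-[(3R)-7-(methoxymethoxy)-8-(3-methylbut-2-enyl)chroman-3-yl]-2-(3-methylbut-2-enyl)cyclohexane-1,3-dione
Product: 21 4-[(3R)-7-(methoxymethoxy)-8-(3-methylbut-2-enyl)chroman-3-yl]-2-(3-methylbut-2-enyl)benzene-1,3-diol, via bis(trimethylsilyl) dienol ether 19 (not isolated), via mono(trimethylsilyl) resorcinol ether 20 (not isolated)
Conditions: TMSOTf (2.4 equiv), Et3N (3.5 equiv), CH2Cl2, 0 °C; then Pd(OAc)2 (1.1 equiv), MeCN, rt; then K2CO3 (10 mol %), MeOH, 0 °C
Reagents that add atoms: none
Why: Saegusa-type dehydrogenation: soft enolisation gives the 2,4-bis(silyloxy)-1,3-diene, divalent palladium attacks its terminal carbon C5', β-hydride elimination from C6' gives a cross-conjugated dienone that tautomerises through C1'–H to the arene, and methanolysis removes the remaining silyl group; C1' and C3' become sp2 while C3 is untouched.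

Step 13
Reactants: 21 4-[(3R)-7-(methoxymethoxy)-8-(3-methylbut-2-enyl)chroman-3-yl]-2-(3-methylbut-2-enyl)benzene-1,3-diol
Product: 22 Kanzonol X, 4-[(3R)-7-hydroxy-8-(3-methylbut-2-enyl)chroman-3-yl]-2-(3-methylbut-2-enyl)benzene-1,3-diol
Conditions: HCl (0.5 M in MeOH), 0 °C → rt, monitored; NaHCO3
Reagents that add atoms: none
Why: Acid-catalysed acetal exchange with methanol releases the C7 phenol; low temperature and short contact keep addition of the phenols to the prenyl double bonds (dimethylchroman formation) slower than acetal cleavage.

## Compound list

1 | resorcinol | Oc1cccc(O)c1 | starting material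
2 | 1,3-bis(methoxymethoxy)benzene | COCOc1cccc(OCOC)c1 | intermediate
3 | prenyl bromide (1-bromo-3-methylbut-2-ene) | CC(C)=CCBr | starting material
4 | 1,3-bis(methoxymethoxy)-2-(3-methylbut-2-enyl)benzene | COCOc1cccc(OCOC)c1CC=C(C)C | intermediate
5 | 2,4-bis(methoxymethoxy)-3-(3-methylbut-2-enyl)benzaldehyde | O=Cc1ccc(OCOC)c(CC=C(C)C)c1OCOC | intermediate
6 | dimethyl succinate | COC(=O)CCC(=O)OC | starting material
7 | (E)-4-[2,4-bis(methoxymethoxy)-3-(3-methylbut-2-enyl)phenyl]-3-(methoxycarbonyl)but-3-enoic acid | OC(=O)C/C(C(=O)OC)=C\c1ccc(OCOC)c(CC=C(C)C)c1OCOC | intermediate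
8 | (3R)-4-[2,4-bis(methoxymethoxy)-3-(3-methylbut-2-enyl)phenyl]-3-(methoxycarbonyl)butanoic acid | OC(=O)C[C@@H](Cc1ccc(OCOC)c(CC=C(C)C)c1OCOC)C(=O)OC | intermediate
9 | (3R)-4-[2,4-bis(methoxymethoxy)-3-(3-methylbut-2-enyl)phenyl]-3-(hydroxymethyl)butanoic acid | OC(=O)C[C@@H](Cc1ccc(OCOC)c(CC=C(C)C)c1OCOC)CO | intermediate (not isolated)
10 | (4R)-4-[2,4-bis(methoxymethoxy)-3-(3-methylbut-2-enyl)benzyl]dihydrofuran-2(3H)-one | O=C1C[C@@H](Cc2ccc(OCOC)c(CC=C(C)C)c2OCOC)CO1 | intermediate (not isolated)
11 | (4R)-4-[2,4-dihydroxy-3-(3-methylbut-2-enyl)benzyl]dihydrofuran-2(3H)-one | O=C1C[C@@H](Cc2ccc(O)c(CC=C(C)C)c2O)CO1 | intermediate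
12 | (4R)-4-[2,4-dihydroxy-3-(3-methylbut-2-enyl)benzyl]-5-hydroxypentan-2-one | CC(=O)C[C@@H](Cc1ccc(O)c(CC=C(C)C)c1O)CO | intermediate
13 | 1-[(3R)-7-hydroxy-8-(3-methylbut-2-enyl)chroman-3-yl]propan-2-one | CC(=O)C[C@@H]1COc2c(CC=C(C)C)c(O)ccc2C1 | intermediate
14 | 1-[(3R)-7-(methoxymethoxy)-8-(3-methylbut-2-enyl)chroman-3-yl]propan-2-one | CC(=O)C[C@@H]1COc2c(CC=C(C)C)c(OCOC)ccc2C1 | intermediate (precursor of the key step)
15 | methyl acrylate | C=CC(=O)OC | starting material
16 | methyl 4-[(3R)-7-(methoxymethoxy)-8-(3-methylbut-2-enyl)chroman-3-yl]-5-oxohexanoate (both epimers at C4) | COC(=O)CCC(C(C)=O)[C@@H]1COc2c(CC=C(C)C)c(OCOC)ccc2C1 | intermediate (not isolated)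
17 | 4-[(3R)-7-(methoxymethoxy)-8-(3-methylbut-2-enyl)chroman-3-yl]cyclohexane-1,3-dione (both epimers at C1') | O=C1CC(=O)C(CC1)[C@@H]2COc3c(CC=C(C)C)c(OCOC)ccc3C2 | intermediate (product of the key step)
18 | 4-[(3R)-7-(methoxymethoxy)-8-(3-methylbut-2-enyl)chroman-3-yl]-2-(3-methylbut-2-enyl)cyclohexane-1,3-dione | O=C1CCC([C@@H]2COc3c(CC=C(C)C)c(OCOC)ccc3C2)C(=O)C1CC=C(C)C | intermediate
19 | (3R)-3-[2,4-bis(trimethylsilyloxy)-3-(3-methylbut-2-enyl)cyclohexa-2,4-dien-1-yl]-7-(methoxymethoxy)-8-(3-methylbut-2-enyl)chroman | C[Si](C)(C)OC1=CCC([C@@H]2COc3c(CC=C(C)C)c(OCOC)ccc3C2)C(O[Si](C)(C)C)=C1CC=C(C)C | intermediate (not isolated)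
20 | 4-[(3R)-7-(methoxymethoxy)-8-(3-methylbut-2-enyl)chroman-3-yl]-2-(3-methylbut-2-enyl)-3-(trimethylsilyloxy)phenol | CC(C)=CCc1c(O)ccc([C@@H]2COc3c(CC=C(C)C)c(OCOC)ccc3C2)c1O[Si](C)(C)C | intermediate (not isolated)
21 | 4-[(3R)-7-(methoxymethoxy)-8-(3-methylbut-2-enyl)chroman-3-yl]-2-(3-methylbut-2-enyl)benzene-1,3-diol | CC(C)=CCc1c(O)ccc([C@@H]2COc3c(CC=C(C)C)c(OCOC)ccc3C2)c1O | intermediate
22 | Kanzonol X, 4-[(3R)-7-hydroxy-8-(3-methylbut-2-enyl)chroman-3-yl]-2-(3-methylbut-2-enyl)benzene-1,3-diol | CC(C)=CCc1c(O)ccc([C@@H]2COc3c(ccc(O)c3CC=C(C)C)C2)c1O | target

## Step count and least certain steps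

Total step count: 13. Longest linear sequence: 13 steps (1 → 22); the route is linear, with 3, 6 and 15 purchased.

Step 10 (key step). What may go wrong: conjugate addition through the less hindered methyl enolate competes with addition through C1', because the branch at C3 crowds the internal carbon; ring closure then delivers the 2-substituted dione. Oligomerisation of the acrylate under alkoxide is a second loss. Fallback, from 14 back to 17: 14 is condensed with benzylamine (4 Å molecular sieves, toluene) to the N-benzyl ketimine F1. Heated with 15 in THF, F1 reacts through its more substituted secondary enamine tautomer, the known regiochemical preference of ketimine Michael additions, to give the imine of the C1' adduct F2. Aqueous acetic acid hydrolyses F2 to keto ester 16, which is isolated this time. KOtBu in THF then closes 16 to 17, a step in which only the methyl carbon can form a six-membered ring.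

Step 12. What may go wrong: palladation at the central carbon C3' followed by β-hydride elimination into the prenyl side chain, engagement of the prenyl alkenes by divalent palladium, or protodesilylation by the acetic acid formed, which returns the dione. Fallback, from 18 back to 21: 18 is converted into its dianion (LDA, 2.2 equiv, THF, −78 → 0 °C) and quenched at the less hindered γ-carbon C5' with PhSeCl at −78 °C to give the selenide 4-[(3R)-7-(methoxymethoxy)-8-(3-methylbut-2-enyl)chroman-3-yl]-2-(3-methylbut-2-enyl)-6-(phenylselanyl)cyclohexane-1,3-dione F3. Oxidation with NaIO4 (NaHCO3, aqueous MeOH) and syn-elimination of the selenoxide give the C5'=C6' enedione, which tautomerises to 21 without any palladium.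

Step 11. What may go wrong: O-alkylation to the enol prenyl ether, a second C-alkylation at C3', and slow reaction of the lipophilic enolate in water. Fallback, from 17 back to 18: Tsuji–Trost allylation with methyl 3-methylbut-2-enyl carbonate and Pd(PPh3)4 in THF at rt under neutral conditions. The soft dione carbon attacks the less hindered terminus of the 1,1-dimethylallyl palladium complex, and any O-allylated material is re-ionised by the catalyst and funnelled to the C-alkylated product. No new compound arises on this path (F0).

Step 7. What may go wrong: a second addition of methyllithium to give the tertiary alcohol, or incomplete reaction because the dilithium bis-phenoxide aggregates; in step 8 the cyclic hemiketal form of 12 may also slow the etherification. Fallback, from 11 back to 14: 11 is opened with Me(MeO)NH·HCl/AlMe3 (excess, CH2Cl2) to (3R)-3-[2,4-dihydroxy-3-(3-methylbut-2-enyl)benzyl]-4-hydroxy-N-methoxy-N-methylbutanamide F4. Mitsunobu closure (PPh3, DIAD) gives 2-[(3R)-7-hydroxy-8-(3-methylbut-2-enyl)chroman-3-yl]-N-methoxy-N-methylacetamide F5. MOMCl/i-Pr2NEt gives the 7-O-methoxymethyl amide F6, and MeMgBr (THF, 0 °C) converts F6 into 14 through the chelated tetrahedral intermediate, which excludes over-addition.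

Step 13. What may go wrong: acid-promoted addition of the ortho phenol oxygens to the prenyl double bonds on either ring (dimethylchroman formation) at a rate comparable to acetal cleavage. The same process threatens the acid stage of step 6, on earlier and cheaper material. Fallback, from 13 to 22, with no protecting group on O7: 13 is taken through the Michael–Claisen annulation with one extra equivalent of KOtBu (the phenoxide is a spectator) to 4-[(3R)-7-hydroxy-8-(3-methylbut-2-enyl)chroman-3-yl]cyclohexane-1,3-dione F7. F7 is C-prenylated with 3 and exactly one equivalent of aqueous KOH, so that only the dione (pKa about 5) and not the phenol (pKa about 10) is ionised, giving the 2-prenyl dione F8. Silylation of all three acidic oxygens (TMSOTf, Et3N), Pd(OAc)2 and methanolysis then give 22 directly, with no acid at the end.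

Step 3. What may go wrong: deprotonation of the benzylic and allylic CH2 of the prenyl group instead of the ring position, leading to side-chain formylation or alkene migration. Fallback, from 3 back to 5: commercial 2,4-dihydroxybenzaldehyde F9 is C-prenylated with 3 in aqueous KOH at the carbon between its two oxygens, a known reaction of modest efficiency, to give 2,4-dihydroxy-3-(3-methylbut-2-enyl)benzaldehyde F10. NaH/MOMCl in DMF converts F10 into 5.

## Further compounds

F1 | step 10 | (R)-N-benzyl-1-[7-(methoxymethoxy)-8-(3-methylbut-2-enyl)chroman-3-yl]propan-2-imine | CC(=NCc1ccccc1)C[C@@H]1COc2c(CC=C(C)C)c(OCOC)ccc2C1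
F2 | step 10 | methyl 5-(benzylimino)-4-[(3R)-7-(methoxymethoxy)-8-(3-methylbut-2-enyl)chroman-3-yl]hexanoate | COC(=O)CCC(C(C)=NCc1ccccc1)[C@@H]1COc2c(CC=C(C)C)c(OCOC)ccc2C1
F3 | step 12 | 4-[(3R)-7-(methoxymethoxy)-8-(3-methylbut-2-enyl)chroman-3-yl]-2-(3-methylbut-2-enyl)-6-(phenylselanyl)cyclohexane-1,3-dione | O=C1C(CC=C(C)C)C(=O)C(CC1[Se]c2ccccc2)[C@@H]3COc4c(CC=C(C)C)c(OCOC)ccc4C3
F0 | step 11 | none | none
F4 | step 7 | (3R)-3-[2,4-dihydroxy-3-(3-methylbut-2-enyl)benzyl]-4-hydroxy-N-methoxy-N-methylbutanamide | CON(C)C(=O)C[C@@H](Cc1ccc(O)c(CC=C(C)C)c1O)CO
F5 | step 7 | 2-[(3R)-7-hydroxy-8-(3-methylbut-2-enyl)chroman-3-yl]-N-methoxy-N-methylacetamide | CON(C)C(=O)C[C@@H]1COc2c(CC=C(C)C)c(O)ccc2C1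
F6 | step 7 | N-methoxy-2-[(3R)-7-(methoxymethoxy)-8-(3-methylbut-2-enyl)chroman-3-yl]-N-methylacetamide | CON(C)C(=O)C[C@@H]1COc2c(CC=C(C)C)c(OCOC)ccc2C1
F7 | step 13 | 4-[(3R)-7-hydroxy-8-(3-methylbut-2-enyl)chroman-3-yl]cyclohexane-1,3-dione | O=C1CC(=O)C(CC1)[C@@H]2COc3c(CC=C(C)C)c(O)ccc3C2
F8 | step 13 | 4-[(3R)-7-hydroxy-8-(3-methylbut-2-enyl)chroman-3-yl]-2-(3-methylbut-2-enyl)cyclohexane-1,3-dione | O=C1CCC([C@@H]2COc3c(CC=C(C)C)c(O)ccc3C2)C(=O)C1CC=C(C)C
F9 | step 3 | 2,4-dihydroxybenzaldehyde | O=Cc1ccc(O)cc1O
F10 | step 3 | 2,4-dihydroxy-3-(3-methylbut-2-enyl)benzaldehyde | O=Cc1ccc(O)c(CC=C(C)C)c1O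
A1 | alternative 1 | (R)-2-{1-[2,4-bis(methoxymethoxy)-3-(3-methylbut-2-enyl)phenyl]-2-[2-(tert-butyldimethylsilyloxy)-4-(methoxymethoxy)-3-(3-methylbut-2-enyl)phenyl]ethyl}-4,4,5,5-tetramethyl-1,3,2-dioxaborolane | CC1(C)OB(OC1(C)C)[C@H](Cc1ccc(OCOC)c(CC=C(C)C)c1O[Si](C)(C)C(C)(C)C)c1ccc(OCOC)c(CC=C(C)C)c1OCOC
A2 | alternative 1 | 1-bromo-2,4-bis(methoxymethoxy)-3-(3-methylbut-2-enyl)benzene | Brc1ccc(OCOC)c(CC=C(C)C)c1OCOC
A3 | alternative 1 | [6-bromo-3-(methoxymethoxy)-2-(3-methylbut-2-enyl)phenoxy](tert-butyl)dimethylsilane | Brc1ccc(OCOC)c(CC=C(C)C)c1O[Si](C)(C)C(C)(C)C
A4 | alternative 1 | 2-ethenyl-4,4,5,5-tetramethyl-1,3,2-dioxaborolane | C=CB1OC(C)(C)C(C)(C)O1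
A5 | alternative 2 | (R)-2-{3-(tert-butyldimethylsilyloxy)-2-[2,4-bis(methoxymethoxy)-3-(3-methylbut-2-enyl)phenyl]propyl}-6-(3-methylbut-2-enyl)-5-(triisopropylsilyloxy)phenol | CC(C)(C)[Si](C)(C)OC[C@H](Cc1ccc(O[Si](C(C)C)(C(C)C)C(C)C)c(CC=C(C)C)c1O)c1ccc(OCOC)c(CC=C(C)C)c1OCOC
A6 | alternative 2 | (R,E)-6-[2,4-bis(methoxymethoxy)-3-(3-methylbut-2-enyl)phenyl]-7-(tert-butyldimethylsilyloxy)-1-diazohept-3-en-2-one | CC(C)(C)[Si](C)(C)OC[C@H](C/C=C/C(=O)C=[N+]=[N-])c1ccc(OCOC)c(CC=C(C)C)c1OCOC
A7 | alternative 2 | triisopropyl[(5-methylhex-4-en-1-yn-1-yl)oxy]silane | CC(C)=CCC#CO[Si](C(C)C)(C(C)C)C(C)C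
A8 | alternative 3 | (3R)-7-(methoxymethoxy)-3-[2,4-bis(methoxymethoxy)-3-(3-methylbut-2-enyl)phenyl]-8-(3-methylbut-2-enyl)chroman-2-ol (both anomers at C2) | CC(C)=CCc1c(OCOC)ccc([C@@H]2C(O)Oc3c(ccc(OCOC)c3CC=C(C)C)C2)c1OCOC
A9 | alternative 3 | 3-(methoxymethoxy)-2-(3-methylbut-2-enyl)-6-[(4-methylphenylsulfonyl)methyl]phenol | Cc1ccc(cc1)S(=O)(=O)Cc1ccc(OCOC)c(CC=C(C)C)c1O
A10 | alternative 3 | 2-[2,4-bis(methoxymethoxy)-3-(3-methylbut-2-enyl)phenyl]acetaldehyde | O=CCc1ccc(OCOC)c(CC=C(C)C)c1OCOC
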